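The constants of the steps are not given, but the readings of the flask, followed so far as the theta run, yield two numbers that can stand in for them, a share and a half-life.

| setting | theta | zeta | flask |
|---|---|---|---|
| substrate | 0.40 M | 0.60 M | 0.40 M |
| remark | the very flask that is asked about, followed so far | run made earlier |  |
| time |  |  | 30 h |

| run | time / h | target / % |
|---|---|---|
| theta | 0.167 | 18 |
| theta | 0.500 | 24 |
| theta | 1.50 | 17 |
| theta | 5.00 | 8 |
| theta | 15.0 | 0 |
| zeta | 0.133 | 16 |
| zeta | 0.417 | 21 |
| zeta | 1.33 | 16 |
| zeta | 4.00 | 6 |
| zeta | 12.0 | 3 |

(readings scatter by 2 percentage points)

- the best time, 30 h at the latest, for target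
- the amount of target, in percent of the substrate charged, at that time

- a species is counted by the substrate in it: one self-condensation product counts as two
- the earlier runs were read with a standard deviation of 2 percentage points
- steps under discussion: substrate <-> intermediate; intermediate <-> target; 2 substrate -> self-condensation product; substrate -> decomposition product

1. Let y be the fraction of the charge standing as target. Where a loss consumes substrate two at a time while target keeps a steady share of the pool of substrate, intermediate and target (a pre-equilibrium), 1/y climbs on a straight line in time.
2. Between 1.50 h and 5.00 h, the theta readings 17 % and 8 % make 1/y climb at 1.89 h⁻¹.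
3. Run back to the start, that line reads a target share s of 32.8 %. The pool half-life, the second-order time in which y falls to half of s, is 1.61 h, so y = s/(1 + t/th).
4. A second-order half-life shrinks as the charge grows, so the zeta run should have 1.07 h. That gives 2.69 % at 12.0 h, where the reading is 3 %, with a scatter of 2 percentage points.
5. The line only falls, and th is longer than 0.500 h, the time of the highest theta reading, so the reckoning here commits to a peak near that time at about the reading of 24 %, under the 25.0 % the line allows there.
6. The forecast says 0.5 h and 24.5 %, adding: “The true maximum may be slightly above the sampled point”.
7. The flask gives 22.7 % at 0.445 h.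

    substrate ⇌ intermediate (K = 0.360, k = 9.30 × 10⁻⁴ s⁻¹)
    intermediate ⇌ target (K = 1.80, k = 0.0180 s⁻¹)
    2 substrate → self-condensation product (k = 7.70 × 10⁻⁴ M⁻¹ s⁻¹)
    substrate → decomposition product (k = 1.40 × 10⁻⁶ s⁻¹)

The peak of target in the flask stays low in part through the return of target to intermediate: the same run without that return reaches 74.4 % against 22.7 %. While that return runs, target stays a share of the pool and drains with it, so the line gives 1.67 % for the flask at 30 h, and the flask holds 1.81 %. The neighbour flask with 0.10 M of substrate has a pool half-life of 6.44 h, so the line gives 5.80 % at the same time, and that flask holds 6.07 %.

(The data come from a simulation on assumed constants, noise included.)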